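**Plan**

1. Own locants: pyrrolidinone N4–C3–C2(CH3)–C26(=O)–C21; piperidine N4–C5–C6–C23–C22–C21; cyclopentane C21–C22–C23–C14–C20; δ-lactone C14–C15–C16–C17(=O)–O19–C20; seven-membered ring C6–C7–C8–C9–C13–C14–C23; cyclopentene C9–C10–C11–C12=C13; C24 is the CH2OH carbon on C23.
2. Cuts, in retrosynthetic order: C12=C13 (ring-closing carbonyl–olefin metathesis of a C13 ketone with a homoprenyl chain on C9); C9–C10 and C2–CH3 (enolate alkylations); O19–C17 and C20–H (reduction, equilibrating lactonisation); C6=C7 (olefin metathesis); C14–C15 (Michael); C6–C23 (reductive Heck); C14–C20 (Claisen); C13–C14 (B-alkyl acyl coupling); C21–C22 (asymmetric allylic alkylation of a 3-oxoproline ester).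
3. Forward ring order: pyrrolidinone (purchased), cyclopentane, piperidine (completing the 2-azabicyclo[3.2.1]octane), seven-membered ring, lactone, cyclopentene.
4. Stereochemistry: C21 from the asymmetric allylic alkylation; C23, C14, C6 and C20 are relayed from C21 through the bridged cage (tether-forced cyclisation, exo-face Michael addition, open-face hydrogenation, lactone trap); C9 by convex-face protonation; C2 by final equilibration.
5. Enabling feature: C12=C13 is the only unsaturation of the five-membered carbocycle, and C13 lies between the quaternary C14 and the C9 methine. The ring is therefore the direct metathesis retron of a C13 ketone that can enolise only toward C9. That one carbonyl first closes the cyclopentane, then activates C23 and C14 for the two quaternary centres, then carries the C9 side chain, and is finally consumed in the last ring closure.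

Key step: step 16

Remark: the (1R,2R) ligand of step 3 is assumed to give the (R) centre at C21; the antipodal ligand would be used if the sense proved opposite.
Remark: where a SMILES carries no configuration at a centre, that centre is epimeric or enolised at that stage (C23 and C14 in 12–20; C14 in 22; C2 in 32–34).

**Route**

Step 1
Reactants: 1 2-methylidenepropane-1,3-diol; 2 tert-butyl(chloro)diphenylsilane
Product: 3 mono-TBDPS ether of diol 1
Conditions: NaH (1.0 equiv), THF, 0 °C; then 2, 0 °C to rt
Reagents that add atoms: tert-butyl(chloro)diphenylsilane (2), CC(C)(C)[Si](Cl)(c1ccccc1)c1ccccc1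
Why: O-Silylation of a symmetric diol through its monosodium alkoxide should give the mono-ether; no stereocentre is involved.

Step 2
Reactants: 3 mono-TBDPS ether; 4 methyl chloroformate
Product: 5 allylic methyl carbonate
Conditions: pyridine, CH2Cl2, 0 °C
Reagents that add atoms: methyl chloroformate (4), COC(=O)Cl
Why: O-Acylation of the primary allylic alcohol provides the carbonate leaving group needed for π-allyl formation; no stereocentre is involved.

Step 3
Reactants: 6 1-tert-butyl 2-ethyl 3-oxopyrrolidine-1,2-dicarboxylate; 5 allylic methyl carbonate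
Product: 7 (2R)-2-allylated 3-oxoproline ester
Conditions: Pd2(dba)3·CHCl3 (2.5 mol %), (1R,2R)-N,N'-bis[2-(diphenylphosphino)benzoyl]cyclohexane-1,2-diamine (7.5 mol %), toluene, 0 °C to rt
Reagents that add atoms: carbonate 5, C=C(COC(=O)OC)CO[Si](c1ccccc1)(c1ccccc1)C(C)(C)C
Why: Tsuji–Trost asymmetric allylic alkylation of a cyclic β-keto ester: zerovalent palladium ionises the carbonate, the released methoxide forms the enolate, and the chiral diphosphine pocket selects one enolate face to set the quaternary C21 (R) centre from which all other centres are relayed, the symmetrical π-allyl termini leaving no regiochemical question.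

Step 4
Reactants: 8 pent-4-enoyl chloride; 9 benzenethiol
Product: 10 S-phenyl pent-4-enethioate
Conditions: pyridine, CH2Cl2, 0 °C
Reagents that add atoms: benzenethiol (9), Sc1ccccc1
Why: Acyl substitution gives the thioester that serves as acyl donor in the Liebeskind–Srogl coupling of step 5; no stereocentre is involved.

Step 5
Reactants: 7 allylated oxoproline ester; 11 9-borabicyclo[3.3.1]nonane; 10 S-phenyl pent-4-enethioate
Product: 13 N-Boc keto ester, via alkylborane 12 (not isolated)
Conditions: 11 (1.1 equiv), THF, 0 °C to rt; then 10, Pd(PPh3)4 (5 mol %), copper thiophene-2-carboxylate Cu(O2CC4H3S) (1.5 equiv), Cs2CO3 (2 equiv), THF, 45 °C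
Reagents that add atoms: S-phenyl pent-4-enethioate (10), C=CCCC(=O)Sc1ccccc1
Why: Anti-Markovnikov hydroboration of the 1,1-disubstituted olefin places boron on the terminal carbon C14, and a Liebeskind–Srogl B-alkyl cross-coupling (zerovalent palladium, monovalent copper carboxylate as thiophile) transfers the pent-4-enoyl group to it under conditions that should leave ketone, esters and carbamate alone; the C23 methine forms as both epimers and is erased in step 8.

Step 6
Reactants: 13 N-Boc keto ester; 14 2,3-dibromoprop-1-ene
Product: 16 N-(2-bromoallyl) keto ester, via amine 15 (not isolated)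
Conditions: CF3CO2H, CH2Cl2, 0 °C; evaporate; then 14, K2CO3, MeCN, 40 °C
Reagents that add atoms: 2,3-dibromoprop-1-ene (14), C=C(Br)CBr
Why: Acidolysis of the tert-butyl carbamate and SN2 N-alkylation by the allylic bromide (the vinylic bromide does not react) attach the vinyl bromide tether to N4; no stereocentre is touched.

Step 7
Reactants: 16 N-(2-bromoallyl) keto ester
Product: 17 spiro β-diketone
Conditions: LiN(SiMe3)2 (2.5 equiv), THF, −78 to 0 °C; AcOH
Reagents that add atoms: none
Why: Intramolecular Claisen condensation (Dieckmann type): the C14 enolate of the C13 ketone acylates the C20 ethyl ester in a 5-(enolexo)-exo-trig closure pulled forward by formation of the β-diketonate, the competing closures leading only to four- or seven-membered rings; C14 stays enolised and C23 epimeric.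

Step 8
Reactants: 17 spiro β-diketone; 18 N-(phenylselanyl)phthalimide
Product: 21 alkylidene 1,3-diketone, via selenide 19 (not isolated), via selenoxide 20 (not isolated)
Conditions: 18, pyridine (cat.), CH2Cl2, rt; then NaIO4, NaHCO3, THF–H2O, 0 °C to rt
Reagents that add atoms: none
Why: α-Selenenylation of the enolised β-diketone at C14 followed by selenoxide syn-elimination, for which C23–H is the only β-hydrogen, should give the C14=C23 olefin from either C23 epimer, NaIO4 oxidising selenium in preference to the tertiary amine.

Step 9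
Reactants: 21 alkylidene 1,3-diketone
Product: 22 bridged tricyclic β-diketone
Conditions: Pd(OAc)2 (10 mol %), PPh3 (20 mol %), HCO2Na, Bu4NCl, DMF, 80 °C
Reagents that add atoms: none
Why: Reductive Heck cyclisation: oxidative addition of zerovalent palladium to the vinyl bromide, 6-exo-trig carbopalladation of the doubly acceptor-activated C14=C23 bond at C23 and formate reduction of the palladium enolate close the piperidine, and because the N4–C5–C6 tether can reach C23 only on the face that carries N4, the quaternary C23 centre (C6 syn to N4, CH2OSi anti) is fixed by C21.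

Step 10
Reactants: 22 bridged tricyclic β-diketone; 23 methyl acrylate
Product: 24 Michael adduct
Conditions: DBU (0.2 equiv), MeCN, rt
Reagents that add atoms: methyl acrylate (23), C=CC(=O)OC
Why: Michael addition of the β-diketone: C14 sits on the two-carbon bridge of the 2-azabicyclo[3.2.1]octane and is attacked on its exo face, anti to the N4–C5–C6 bridge, so the propanoate chain becomes cis to C24 and the pentenoyl group is turned toward C6.

Step 11
Reactants: 24 Michael adduct
Product: 25 tetracyclic cycloheptene
Conditions: p-TsOH·H2O (1.1 equiv), CH2Cl2; second-generation Grubbs catalyst RuCl2(=CHPh)(PCy3)(H2IMes) (10 mol %), 40 °C; aq NaHCO3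
Reagents that add atoms: none
Why: Ring-closing olefin metathesis between the C6 exo-methylene and the terminal olefin of the endo pentenoyl chain (amine masked as its ammonium tosylate) should close the seven-membered ring as the C6=C7 olefin with loss of ethene; no stereocentre is formed.

Step 12
Reactants: 25 tetracyclic cycloheptene
Product: 26 saturated triketone ester
Conditions: H2 (1 atm), Pd/C (10 %), EtOAc, rt
Reagents that add atoms: none
Why: Heterogeneous hydrogenation should deliver hydrogen to C6=C7 from the open face of the piperidine ring, opposite the C14–C20 bridge, leaving H6 axial and C7 equatorial as the target requires.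

Step 13
Reactants: 26 saturated triketone ester
Product: 28 keto lactone, via hydroxy ester 27 (not isolated)
Conditions: LiN(SiMe3)2 (2.3 equiv), THF, −78 °C; LiBH4, −78 to 0 °C; AcOH; then DBU, toluene, 80 °C
Reagents that add atoms: none
Why: With the two enolisable ketones (C26, C13) masked in situ as lithium enolates, LiBH4 reduces only the non-enolisable C20 ketone, probably from the exo face to the endo alcohol 27; DBU then equilibrates C20 by retro-aldol/aldol through the C21 enolate (C21 cannot invert because it is tied into the cage) until the exo alkoxide, the only one that reaches the ester, is removed as the cis-fused δ-lactone (aldol equilibration with lactone trap).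

Step 14
Reactants: 28 keto lactone; 29 iodomethane
Product: 30 C2-methyl keto lactone
Conditions: LiN(SiMe3)2 (1.0 equiv), THF, −78 to −40 °C; then 29, −78 °C
Reagents that add atoms: iodomethane (29), CI
Why: Enolate alkylation at C2, the more acidic α-methylene (five-membered α-amino ketone, whereas the C13 carbonyl is shielded by C14), with iodomethane approaching anti to C20; the new C2 centre is labile and is finally fixed in step 17.

Step 15
Reactants: 30 C2-methyl keto lactone; 31 5-bromo-2-methylpent-2-ene
Product: 33 metathesis precursor, via 9-epi ketone 32 (not isolated)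
Conditions: KN(SiMe3)2 (2.3 equiv), THF–DMPU, −78 °C; 31, Bu4NI (cat.), −78 to −30 °C; KN(SiMe3)2 (1.5 equiv), −30 to 0 °C; AcOH in THF, −78 °C
Reagents that add atoms: 5-bromo-2-methylpent-2-ene (31), CC(C)=CCCBr
Why: Alkylation of the bis-enolate occurs at C9, the only enolate carbon that does not become quaternary, on the convex face to give 32, and re-enolisation followed by kinetic protonation from the same convex face inverts C9 so that C10 lies on the cage side as in the target, C2 being reprotonated without control.

Step 16
Reactants: 33 metathesis precursor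
Product: 34 hexacyclic silyl ether
Conditions: HBF4·OEt2 (1.05 equiv), ClCH2CH2Cl, 0 °C; FeCl3 (0.3 equiv), 50 °C; aq NaHCO3
Reagents that add atoms: none
Why: The C13 carbonyl, activated by FeCl3, and the C12=C(CH3)2 olefin combine in an asynchronous, concerted [2+2] cycloaddition to an oxetane, and Lewis acid-assisted retro-[2+2] cleavage of the oxetane expels acetone and leaves the C12=C13 double bond. The closest known reaction type is the FeCl3-catalysed ring-closing carbonyl–olefin metathesis of aliphatic ketones that carry a pendant isopropylidene olefin, which gives cyclopentenes. The cyclopentene closes through the C12–C13 bond in a 5-exo-trig attack of the nucleophilic olefin carbon C12 on the carbonyl carbon, with the carbonyl oxygen and the isopropylidene carbon outside the new ring. No stereocentre is created: C9, set in step 15, only has to be preserved, and it is locked as soon as C13 becomes olefinic. The step needs site selectivity for the C13 ketone over the C26 ketone and the lactone, secured because only C13 has the olefin within five-membered reach, and it needs the double bond at C12=C13 and not in the more substituted C9=C13 position, which the mechanism guarantees because carbon replaces oxygen at C13. Prior protonation of N4 keeps the amine from binding the catalyst, and the quaternary C14 blocks enolisation on that side.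

Step 17
Reactants: 34 hexacyclic silyl ether
Product: 36 CNP0180795.1, via silyl ether 35 (not isolated)
Conditions: DBU (0.5 equiv), CH2Cl2, rt; then HF·pyridine, THF, 0 °C to rt
Reagents that add atoms: none
Why: Base equilibration through the C26 enolate should bring C2 to the more stable configuration with the methyl anti to C20 (no other centre is epimerisable once C13 is olefinic), and HF·pyridine cleaves the silyl ether to free the C24 hydroxyl.

**Compound list**

1 | 2-methylidenepropane-1,3-diol | C=C(CO)CO | starting material
2 | tert-butyl(chloro)diphenylsilane | CC(C)(C)[Si](Cl)(c1ccccc1)c1ccccc1 | starting material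
3 | 2-({[tert-butyl(diphenyl)silyl]oxy}methyl)prop-2-en-1-ol | C=C(CO)CO[Si](c1ccccc1)(c1ccccc1)C(C)(C)C | intermediate
4 | methyl chloroformate | COC(=O)Cl | starting material
5 | 2-({[tert-butyl(diphenyl)silyl]oxy}methyl)prop-2-en-1-yl methyl carbonate | C=C(COC(=O)OC)CO[Si](c1ccccc1)(c1ccccc1)C(C)(C)C | intermediate
6 | 1-tert-butyl 2-ethyl 3-oxopyrrolidine-1,2-dicarboxylate (racemic, enolisable) | CCOC(=O)C1N(C(=O)OC(C)(C)C)CCC1=O | starting material
7 | 1-tert-butyl 2-ethyl (2R)-2-[2-({[tert-butyl(diphenyl)silyl]oxy}methyl)prop-2-en-1-yl]-3-oxopyrrolidine-1,2-dicarboxylate | CC(C)(C)OC(=O)N1CCC(=O)[C@@]1(C(=O)OCC)CC(=C)CO[Si](c2ccccc2)(c2ccccc2)C(C)(C)C | intermediate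
8 | pent-4-enoyl chloride | C=CCCC(=O)Cl | starting material
9 | benzenethiol | Sc1ccccc1 | starting material
10 | S-phenyl pent-4-enethioate | C=CCCC(=O)Sc1ccccc1 | intermediate
11 | 9-borabicyclo[3.3.1]nonane | B1C2CCCC1CCC2 | starting material
12 | B-alkyl-9-borabicyclononane from 7 (boron on C14; C23 epimers; C21 R) | CC(C)(C)OC(=O)N1CCC(=O)[C@@]1(C(=O)OCC)CC(CO[Si](c2ccccc2)(c2ccccc2)C(C)(C)C)CB2C3CCCC2CCC3 | intermediate
13 | 1-tert-butyl 2-ethyl (2R)-2-[2-({[tert-butyl(diphenyl)silyl]oxy}methyl)-4-oxooct-7-en-1-yl]-3-oxopyrrolidine-1,2-dicarboxylate (epimers at the side-chain methine) | CC(C)(C)OC(=O)N1CCC(=O)[C@@]1(C(=O)OCC)CC(CO[Si](c2ccccc2)(c2ccccc2)C(C)(C)C)CC(=O)CCC=C | intermediate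
14 | 2,3-dibromoprop-1-ene | C=C(Br)CBr | starting material
15 | ethyl (2R)-2-[2-({[tert-butyl(diphenyl)silyl]oxy}methyl)-4-oxooct-7-en-1-yl]-3-oxopyrrolidine-2-carboxylate (free secondary amine) | N1CCC(=O)[C@@]1(C(=O)OCC)CC(CO[Si](c2ccccc2)(c2ccccc2)C(C)(C)C)CC(=O)CCC=C | intermediate
16 | ethyl (2R)-1-(2-bromoprop-2-en-1-yl)-2-[2-({[tert-butyl(diphenyl)silyl]oxy}methyl)-4-oxooct-7-en-1-yl]-3-oxopyrrolidine-2-carboxylate | C=C(Br)CN1CCC(=O)[C@@]1(C(=O)OCC)CC(CO[Si](c2ccccc2)(c2ccccc2)C(C)(C)C)CC(=O)CCC=C | intermediate
17 | (5R)-1-(2-bromoprop-2-en-1-yl)-8-({[tert-butyl(diphenyl)silyl]oxy}methyl)-7-(pent-4-enoyl)-1-azaspiro[4.4]nonane-4,6-dione (enolised at C7, epimers at C8) | C=C(Br)CN1CCC(=O)[C@@]12CC(CO[Si](c3ccccc3)(c3ccccc3)C(C)(C)C)C(C(=O)CCC=C)C2=O | intermediate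
18 | N-(phenylselanyl)phthalimide | O=C1c2ccccc2C(=O)N1[Se]c1ccccc1 | starting material
19 | 7-(phenylselanyl) derivative of 17 | C=C(Br)CN1CCC(=O)[C@@]12CC(CO[Si](c3ccccc3)(c3ccccc3)C(C)(C)C)C(C(=O)CCC=C)([Se]c3ccccc3)C2=O | intermediate
20 | selenoxide of 19 | C=C(Br)CN1CCC(=O)[C@@]12CC(CO[Si](c3ccccc3)(c3ccccc3)C(C)(C)C)C(C(=O)CCC=C)([Se](=O)c3ccccc3)C2=O | intermediate
21 | (5R)-1-(2-bromoprop-2-en-1-yl)-8-({[tert-butyl(diphenyl)silyl]oxy}methyl)-7-(pent-4-enoyl)-1-azaspiro[4.4]non-7-ene-4,6-dione | C=C(Br)CN1CCC(=O)[C@@]12CC(CO[Si](c3ccccc3)(c3ccccc3)C(C)(C)C)=C(C(=O)CCC=C)C2=O | intermediate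
22 | tricyclic β-diketone: 2-azabicyclo[3.2.1]octane (bridges N4–C5–C6, C20–C14 and C22 between C21 and C23) fused at N4–C21 to the pyrrolidin-3-one; C6 exo-methylene, C20 ketone, C14-H bearing pent-4-enoyl (enolisable), C23 CH2OTBDPS anti to the N4–C5–C6 bridge; C21 and C23 as in the target | C1CN2CC(=C)[C@]3(CO[Si](c4ccccc4)(c4ccccc4)C(C)(C)C)C[C@@]2(C1=O)C(=O)C3C(=O)CCC=C | intermediate
23 | methyl acrylate | C=CC(=O)OC | starting material
24 | as 22 with C14 quaternary: CH2CH2CO2CH3 on the exo face (anti to the N4–C5–C6 bridge), pent-4-enoyl endo; C14, C21, C23 as in the target | C1CN2CC(=C)[C@]3(CO[Si](c4ccccc4)(c4ccccc4)C(C)(C)C)C[C@@]2(C1=O)C(=O)[C@]3(CCC(=O)OC)C(=O)CCC=C | intermediate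
25 | tetracyclic triketone ester with the seven-membered ring closed (C6=C7 olefin, C13 ketone); C14, C21, C23 as in the target | C1CN2CC3=CCCC(=O)[C@@]5(CCC(=O)OC)C(=O)[C@@]2(C[C@@]35CO[Si](c2ccccc2)(c2ccccc2)C(C)(C)C)C1=O | intermediate
26 | 6,7-dihydro derivative of 25, H6 anti to the C14–C20 bridge (C6 as in the target) | C1CN2C[C@H]3CCCC(=O)[C@@]5(CCC(=O)OC)C(=O)[C@@]2(C[C@@]35CO[Si](c2ccccc2)(c2ccccc2)C(C)(C)C)C1=O | intermediate
27 | C20 alcohol of 26 with the hydroxyl endo (syn to the N4–C5–C6 bridge, trans to the propanoate chain) | C1CN2C[C@H]3CCCC(=O)[C@@]5(CCC(=O)OC)[C@@H](O)[C@@]2(C[C@@]35CO[Si](c2ccccc2)(c2ccccc2)C(C)(C)C)C1=O | intermediate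
28 | pentacyclic keto lactone: δ-lactone closed on the exo C20 oxygen; C13 and C26 ketones, C2 and C9 methylene, C24 O-TBDPS; C6, C14, C20, C21, C23 as in the target | C1CN2C[C@H]3CCCC(=O)[C@@]45CCC(=O)O[C@@H]4[C@@]2(C[C@@]35CO[Si](c2ccccc2)(c2ccccc2)C(C)(C)C)C1=O | intermediate
29 | iodomethane | CI | starting material
30 | 28 with a methyl group on C2 anti to C20 (C2 as in the target) | C[C@@H]1CN2C[C@H]3CCCC(=O)[C@@]45CCC(=O)O[C@@H]4[C@@]2(C[C@@]35CO[Si](c2ccccc2)(c2ccccc2)C(C)(C)C)C1=O | intermediate
31 | 5-bromo-2-methylpent-2-ene | CC(C)=CCCBr | starting material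
32 | 9-epimer of 33 (4-methylpent-3-enyl group on the convex face), present in the flask as its C2 potassium enolate | CC1CN2C[C@H]3CC[C@H](CCC=C(C)C)C(=O)[C@@]45CCC(=O)O[C@@H]4[C@@]2(C[C@@]35CO[Si](c2ccccc2)(c2ccccc2)C(C)(C)C)C1=O | intermediate
33 | metathesis precursor: 30 carrying a 4-methylpent-3-en-1-yl chain on C9 with H9 on the convex face (C9 as in the target); C2 epimers | CC1CN2C[C@H]3CC[C@@H](CCC=C(C)C)C(=O)[C@@]45CCC(=O)O[C@@H]4[C@@]2(C[C@@]35CO[Si](c2ccccc2)(c2ccccc2)C(C)(C)C)C1=O | intermediate
34 | O-TBDPS ether of the target as C2 epimers | CC1CN2C[C@H]3CC[C@H]4CCC=C4[C@@]45CCC(=O)O[C@@H]4[C@@]2(C[C@@]35CO[Si](c2ccccc2)(c2ccccc2)C(C)(C)C)C1=O | intermediate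
35 | O-TBDPS ether of the target (C2 equilibrated) | C[C@@H]1CN2C[C@H]3CC[C@H]4CCC=C4[C@@]45CCC(=O)O[C@@H]4[C@@]2(C[C@@]35CO[Si](c2ccccc2)(c2ccccc2)C(C)(C)C)C1=O | intermediate
36 | CNP0180795.1: hexacyclic amino keto lactone with free C24 hydroxymethyl, all centres as in the given structure | C[C@@H]1CN2C[C@H]3CC[C@H]4CCC=C4[C@@]45CCC(=O)O[C@@H]4[C@@]2(C[C@@]35CO)C1=O | target

**Count and risks**

Total step count: 17. Longest linear sequence: 16 steps (steps 1–3 and 5–17).

Steps most likely to fail:

Step 16. Acid-promoted enolisation of the C13 ketone may epimerise C9 before the ring closes. The ammonium centre or traces of free amine may also sequester the iron catalyst, or the oxetane may fail to fragment and divert into a carbonyl-ene pathway. Fallback: setting out from 33, ozonolysis (O3, CH2Cl2–MeOH, CF3CO2H to protonate N4, −78 °C; Me2S) cleaves the isopropylidene olefin to the keto aldehyde F1. An intramolecular McMurry coupling (TiCl3, Zn–Cu, DME, reflux, high dilution) then joins C12 to C13 as the olefin and returns to the route at 34.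

Step 15. Alkylation may occur at the wrong enolate (C2 or oxygen), proton exchange between the enolates may lead to over-alkylation, and the kinetic protonation may show poor facial discrimination. Fallback: setting out from 30, the kinetic C9 lithium enolate (LiN(iPr)2, 1.05 equiv, THF, −78 °C) is added to 4-methylpent-3-enal F2, made from commercial 4-methylpent-3-en-1-ol with SO3·pyridine, DMSO and Et3N, to give the aldol F3. Mesylation and elimination (MsCl, Et3N; DBU) give the (E)-alkylidene ketone F4. Conjugate reduction with [(Ph3P)CuH]6 generates only the C9 enolate, which is protonated from the convex face, and the route is rejoined at 33 with C2 untouched.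

Step 13. Incomplete enolate masking may lead to reduction of the C26 or C13 ketone or of the ester, and the ring-opened β-keto aldehyde of the retro-aldol equilibration may decompose (deformylation) before it recloses. Fallback: setting out from 26, Me3SnOH (ClCH2CH2Cl, 80 °C) hydrolyses the methyl ester to the keto acid F5. Ionic hydrogenation (Et3SiH, CF3CO2H, CH2Cl2) then reduces the cyclic acyloxycarbenium ion formed between the acid and the C20 ketone. The tether allows only the cis-fused lactone, and the route is rejoined at 28.

Further compounds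
F1 | step 16 | keto aldehyde: 33 with the side chain on C9 shortened to CH2CH2CHO (C12 aldehyde) | CC1CN2C[C@H]3CC[C@@H](CCC=O)C(=O)[C@@]45CCC(=O)O[C@@H]4[C@@]2(C[C@@]35CO[Si](c2ccccc2)(c2ccccc2)C(C)(C)C)C1=O
F2 | step 15 | 4-methylpent-3-enal | CC(C)=CCC=O
F3 | step 15 | aldol: 30 carrying a 1-hydroxy-4-methylpent-3-en-1-yl group on C9 (epimers at C9 and C10) | C[C@@H]1CN2C[C@H]3CCC(C(O)CC=C(C)C)C(=O)[C@@]45CCC(=O)O[C@@H]4[C@@]2(C[C@@]35CO[Si](c2ccccc2)(c2ccccc2)C(C)(C)C)C1=O
F4 | step 15 | (E)-alkylidene ketone: 30 with a C9=C10 double bond to the 4-methylpent-3-enylidene group | C[C@@H]1CN2C[C@H]3CC/C(=C\CC=C(C)C)C(=O)[C@@]45CCC(=O)O[C@@H]4[C@@]2(C[C@@]35CO[Si](c2ccccc2)(c2ccccc2)C(C)(C)C)C1=O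
F5 | step 13 | keto acid: 26 with the methyl ester hydrolysed to CO2H | C1CN2C[C@H]3CCCC(=O)[C@@]5(CCC(=O)O)C(=O)[C@@]2(C[C@@]35CO[Si](c2ccccc2)(c2ccccc2)C(C)(C)C)C1=O
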